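**Strategy.** The pyran ring is closed last, through the O1–C2 bond. The precursor is a cis-epoxide (from a Z-alkene) whose benzylic carbon carries the 3,4-dibenzyloxyphenyl B ring and whose other carbon is joined by one CH2 to the carbon between the two hydroxyls of a 5-benzyloxyresorcinol. Unmasking the two equivalent phenols triggers a 6-endo, invertive epoxide opening: one phenol becomes O1, its twin ends as the free C5–OH, the epoxide oxygen becomes the C3–OH, and the cis C2/C3 relationship is copied from the epoxide. The step exploits the local twofold symmetry of the A ring (O1 and O–C5 equivalent, O–C7 unique) and the benzylic activation of C2. Both hydroxyls are then galloylated together.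

Key step: step 8

Remark: the (S,S)-Mn(salen) catalyst in step 7 is assumed to show the facial sense it shows with cis-β-methylstyrene and indene (benzylic carbon S); if the opposite sense is found, the (R,R)-catalyst is used.

Step 1
Reactants: 1 2,4,6-trihydroxybenzaldehyde
Product: 2 4-(benzyloxy)-2,6-dihydroxybenzaldehyde
Conditions: BnBr (1.0 equiv), NaHCO3 (1.2 equiv), DMF, 40 °C
Reagents that add atoms: benzyl bromide, BrCc1ccccc1
Why: Williamson etherification; the 4-OH is the most acidic phenol and the only one not hydrogen-bonded to the formyl group, so one equivalent of weak base and BnBr should alkylate it selectively.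

Step 2
Reactants: 2 4-(benzyloxy)-2,6-dihydroxybenzaldehyde
Product: 3 4-(benzyloxy)-2,6-bis[(triisopropylsilyl)oxy]benzaldehyde
Conditions: TIPSOTf (2.4 equiv), 2,6-lutidine, CH2Cl2, 0 °C → rt
Reagents that add atoms: triisopropylsilyl trifluoromethanesulfonate, CC(C)[Si](OS(=O)(=O)C(F)(F)F)(C(C)C)C(C)C
Why: Silylation with the silyl triflate and a hindered base should cap both chelated phenols as aryl TIPS ethers, which tolerate organolithiums and acid, resist O→O silyl migration and are cleaved by fluoride.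

Step 3
Reactants: 4 3,4-bis(benzyloxy)benzaldehyde
Product: 5 1,2-bis(benzyloxy)-4-ethynylbenzene
Conditions: Ohira–Bestmann reagent, K2CO3, MeOH/THF, rt
Reagents that add atoms: dimethyl (1-diazo-2-oxopropyl)phosphonate, COP(=O)(OC)C(=[N+]=[N-])C(C)=O
Why: Ohira–Bestmann (Seyferth–Gilbert) homologation converts the aryl aldehyde into the terminal alkyne under mild base that leaves the benzyl ethers alone.

Step 4
Reactants: 5 1,2-bis(benzyloxy)-4-ethynylbenzene and 3 4-(benzyloxy)-2,6-bis[(triisopropylsilyl)oxy]benzaldehyde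
Product: 7 rac-1-{4-(benzyloxy)-2,6-bis[(triisopropylsilyl)oxy]phenyl}-3-[3,4-bis(benzyloxy)phenyl]prop-2-yn-1-ol, via lithium arylacetylide 6 (not isolated)
Conditions: n-BuLi, THF, −78 °C; then 3, −78 °C; AcOH quench at −78 °C
Reagents that add atoms: n-butyllithium, [Li]CCCC (supplies the lithium of 6; no atom other than hydrogen reaches 7)
Why: Deprotonation of the alkyne and 1,2-addition of the lithium acetylide to the hindered, non-enolisable aldehyde; the carbinol stereocentre forms as a racemate and is erased in step 5.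

Step 5
Reactants: 7 rac-1-{4-(benzyloxy)-2,6-bis[(triisopropylsilyl)oxy]phenyl}-3-[3,4-bis(benzyloxy)phenyl]prop-2-yn-1-ol
Product: 8 1-{4-(benzyloxy)-2,6-bis[(triisopropylsilyl)oxy]phenyl}-3-[3,4-bis(benzyloxy)phenyl]prop-2-yne
Conditions: Et3SiH (3 equiv), TFA (2 equiv), CH2Cl2, −40 → −10 °C
Reagents that add atoms: none
Why: Ionic hydrogenation (Kursanov–Parnes reduction); the trioxygenated benzylic, propargylic cation forms readily and should be trapped by hydride at the benzylic carbon.

Step 6
Reactants: 8 1-{4-(benzyloxy)-2,6-bis[(triisopropylsilyl)oxy]phenyl}-3-[3,4-bis(benzyloxy)phenyl]prop-2-yne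
Product: 9 (Z)-1-[3,4-bis(benzyloxy)phenyl]-3-{4-(benzyloxy)-2,6-bis[(triisopropylsilyl)oxy]phenyl}prop-1-ene
Conditions: H2 (1 atm), Lindlar catalyst, quinoline, EtOAc, rt
Reagents that add atoms: none
Why: Lindlar semihydrogenation adds H2 syn to the alkyne and should give the Z-alkene without touching benzyl or silyl ethers.

Step 7
Reactants: 9 (Z)-1-[3,4-bis(benzyloxy)phenyl]-3-{4-(benzyloxy)-2,6-bis[(triisopropylsilyl)oxy]phenyl}prop-1-ene
Product: 10 (2S,3R)-2-[3,4-bis(benzyloxy)phenyl]-3-{4-(benzyloxy)-2,6-bis[(triisopropylsilyl)oxy]benzyl}oxirane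
Conditions: (S,S)-Jacobsen Mn(salen)Cl (5 mol %), mCPBA (2 equiv), NMO (5 equiv), CH2Cl2, −78 °C; Et3N-deactivated silica
Reagents that add atoms: meta-chloroperoxybenzoic acid, OOC(=O)c1cccc(Cl)c1
Why: Jacobsen–Katsuki epoxidation, the method of choice for cis-β-substituted styrenes; the alkene geometry fixes the cis relationship and the catalyst the absolute configuration of both epoxide carbons.

Step 8
Reactants: 10 (2S,3R)-2-[3,4-bis(benzyloxy)phenyl]-3-{4-(benzyloxy)-2,6-bis[(triisopropylsilyl)oxy]benzyl}oxirane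
Product: 12 (2R,3R)-7-(benzyloxy)-2-[3,4-bis(benzyloxy)phenyl]chromane-3,5-diol, via diphenol cis-epoxide 11 (not isolated)
Conditions: TBAF/AcOH (1:1, 2.4 equiv), THF, −20 °C; cold aqueous wash; then (PhO)2P(O)OH (10 mol %), PhMe, −20 → 0 °C
Reagents that add atoms: none
Why: Fluoride buffered with AcOH cleaves both aryl TIPS ethers to give 11, and one phenol then attacks the acid-activated epoxide at the benzylic carbon C2 from the face opposite the epoxide oxygen, forming the O1–C2 bond. The closest known reaction type is the acid-promoted 6-endo cyclisation of hydroxy- and phenol-tethered aryl or vinyl epoxides to tetrahydropyrans and chroman-3-ols. The pyran ring closes in the 6-endo-tet mode. C2 is set by inversion of the (2S) epoxide carbon to (2R), and C3 keeps the (3R) configuration installed in step 7, so the cis-epoxide becomes the 2,3-cis flavan. The step needs 6-endo over 5-exo attack, which the 3,4-dibenzyloxyphenyl group secures by making C2 the more electrophilic carbon under acid, and inversion over ionisation, which a weak bifunctional acid in a non-polar solvent at low temperature should favour. No selectivity between the two phenols is needed because rotation about the C4–C4a bond interconverts them; the unused one can hydrogen-bond to the epoxide oxygen and ends as the free C5–OH.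

Step 9
Reactants: 12 (2R,3R)-7-(benzyloxy)-2-[3,4-bis(benzyloxy)phenyl]chromane-3,5-diol and 13 3,4,5-tris(benzyloxy)benzoic acid
Product: 14 (2R,3R)-7-(benzyloxy)-2-[3,4-bis(benzyloxy)phenyl]chromane-3,5-diyl bis[3,4,5-tris(benzyloxy)benzoate]
Conditions: 13 (3 equiv), DCC (3 equiv), DMAP (0.5 equiv), CH2Cl2, rt
Reagents that add atoms: none
Why: Steglich esterification; with excess acid, carbodiimide and DMAP both the phenolic 5-OH and the axial secondary 3-OH should be acylated without touching C2 or C3.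

Step 10
Reactants: 14 (2R,3R)-7-(benzyloxy)-2-[3,4-bis(benzyloxy)phenyl]chromane-3,5-diyl bis[3,4,5-tris(benzyloxy)benzoate]
Product: 15 epicatechin 3,5-di-O-gallate
Conditions: H2 (1 atm), Pd(OH)2/C, THF/EtOAc, rt
Reagents that add atoms: none
Why: Hydrogenolysis of the nine O-benzyl ethers over Pearlman's catalyst under neutral, non-alcoholic conditions should leave both esters and the C2–O1 ether intact.

**Compound list**

1 | 2,4,6-trihydroxybenzaldehyde | O=Cc1c(O)cc(O)cc1O | starting material
2 | 4-(benzyloxy)-2,6-dihydroxybenzaldehyde | O=Cc1c(O)cc(OCc2ccccc2)cc1O | intermediate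
3 | 4-(benzyloxy)-2,6-bis[(triisopropylsilyl)oxy]benzaldehyde | O=Cc1c(O[Si](C(C)C)(C(C)C)C(C)C)cc(OCc2ccccc2)cc1O[Si](C(C)C)(C(C)C)C(C)C | intermediate
4 | 3,4-bis(benzyloxy)benzaldehyde | O=Cc1ccc(OCc2ccccc2)c(OCc2ccccc2)c1 | starting material
5 | 1,2-bis(benzyloxy)-4-ethynylbenzene | C#Cc1ccc(OCc2ccccc2)c(OCc2ccccc2)c1 | intermediate
6 | lithium [3,4-bis(benzyloxy)phenyl]acetylide | [Li]C#Cc1ccc(OCc2ccccc2)c(OCc2ccccc2)c1 | intermediate
7 | rac-1-{4-(benzyloxy)-2,6-bis[(triisopropylsilyl)oxy]phenyl}-3-[3,4-bis(benzyloxy)phenyl]prop-2-yn-1-ol | OC(C#Cc1ccc(OCc2ccccc2)c(OCc2ccccc2)c1)c1c(O[Si](C(C)C)(C(C)C)C(C)C)cc(OCc2ccccc2)cc1O[Si](C(C)C)(C(C)C)C(C)C | intermediate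
8 | 1-{4-(benzyloxy)-2,6-bis[(triisopropylsilyl)oxy]phenyl}-3-[3,4-bis(benzyloxy)phenyl]prop-2-yne | C(C#Cc1ccc(OCc2ccccc2)c(OCc2ccccc2)c1)c1c(O[Si](C(C)C)(C(C)C)C(C)C)cc(OCc2ccccc2)cc1O[Si](C(C)C)(C(C)C)C(C)C | intermediate
9 | (Z)-1-[3,4-bis(benzyloxy)phenyl]-3-{4-(benzyloxy)-2,6-bis[(triisopropylsilyl)oxy]phenyl}prop-1-ene | C(/C=C\c1ccc(OCc2ccccc2)c(OCc2ccccc2)c1)c1c(O[Si](C(C)C)(C(C)C)C(C)C)cc(OCc2ccccc2)cc1O[Si](C(C)C)(C(C)C)C(C)C | intermediate
10 | (2S,3R)-2-[3,4-bis(benzyloxy)phenyl]-3-{4-(benzyloxy)-2,6-bis[(triisopropylsilyl)oxy]benzyl}oxirane | c1ccccc1COc1ccc(cc1OCc1ccccc1)[C@@H]2O[C@@H]2Cc1c(O[Si](C(C)C)(C(C)C)C(C)C)cc(OCc3ccccc3)cc1O[Si](C(C)C)(C(C)C)C(C)C | intermediate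
11 | (2S,3R)-2-[3,4-bis(benzyloxy)phenyl]-3-[4-(benzyloxy)-2,6-dihydroxybenzyl]oxirane | c1ccccc1COc1ccc(cc1OCc1ccccc1)[C@@H]2O[C@@H]2Cc1c(O)cc(OCc3ccccc3)cc1O | intermediate
12 | (2R,3R)-7-(benzyloxy)-2-[3,4-bis(benzyloxy)phenyl]chromane-3,5-diol | Oc1cc(OCc3ccccc3)cc2c1C[C@@H](O)[C@@H](c1ccc(OCc3ccccc3)c(OCc3ccccc3)c1)O2 | intermediate
13 | 3,4,5-tris(benzyloxy)benzoic acid | OC(=O)c1cc(OCc2ccccc2)c(OCc2ccccc2)c(OCc2ccccc2)c1 | starting material
14 | (2R,3R)-7-(benzyloxy)-2-[3,4-bis(benzyloxy)phenyl]chromane-3,5-diyl bis[3,4,5-tris(benzyloxy)benzoate] | O=C(Oc1cc(OCc3ccccc3)cc2c1C[C@@H](OC(=O)c1cc(OCc3ccccc3)c(OCc3ccccc3)c(OCc3ccccc3)c1)[C@@H](c1ccc(OCc3ccccc3)c(OCc3ccccc3)c1)O2)c1cc(OCc3ccccc3)c(OCc3ccccc3)c(OCc3ccccc3)c1 | intermediate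
15 | epicatechin 3,5-di-O-gallate, (2R,3R) | O=C(Oc1cc(O)cc2c1C[C@@H](OC(=O)c1cc(O)c(O)c(O)c1)[C@@H](c1ccc(O)c(O)c1)O2)c1cc(O)c(O)c(O)c1 | target

**Total step count:** 10. **Longest linear sequence:** 9 steps (steps 1, 2, 4–10, from 1).

**Steps most likely to fail**

Step 8 (key step). The benzylic C2–O bond of the electron-rich epoxide may ionise before the phenol arrives, so that the anti stereospecificity is partly lost and the C2 epimer forms beside 12; attack at C3 (5-exo) is the other possible leak. The fallback sets out from 12 as obtained with its C2 epimer and comes back at 12; it moves stereocontrol from the epoxide opening to a reduction after ring closure. The phenol is silylated selectively (TIPSCl, imidazole, DMF, 0 °C) to (3R)-7-(benzyloxy)-2-[3,4-bis(benzyloxy)phenyl]-5-[(triisopropylsilyl)oxy]chroman-3-ol F1 (both C2 epimers). Dess–Martin oxidation (NaHCO3, CH2Cl2) gives 7-(benzyloxy)-2-[3,4-bis(benzyloxy)phenyl]-5-[(triisopropylsilyl)oxy]chroman-3-one F2, in which C2–H is acidic so that both epimers converge. Noyori–Ikariya transfer hydrogenation under dynamic kinetic resolution (RuCl(p-cymene)(TsDPEN), HCO2H/Et3N, using the catalyst enantiomer that delivers the 3R carbinol, to be assigned on a test scale) should give the cis alcohol (2R,3R)-7-(benzyloxy)-2-[3,4-bis(benzyloxy)phenyl]-5-[(triisopropylsilyl)oxy]chroman-3-ol F3. TBAF/AcOH then returns 12.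

Step 7. Oxygen transfer from the Mn-oxo species is stepwise, so a radical intermediate may rotate before ring closure (cis-to-trans leakage), and the bulky benzylic substituent may lower facial selectivity. The fallback sets out from 9 and comes back at 10. It replaces the metal-oxo manifold by a concerted, metal-free dioxirane transfer: Shi epoxidation with the carbohydrate-derived oxazolidinone ketone developed for cis-olefins (Oxone, K2CO3 buffer, MeCN/DMM, 0 °C, the catalyst antipode that gives the 2S,3R epoxide). This path cannot isomerise the alkene geometry and makes no new compound (F0).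

Step 1. Alkylation may not stop at the 4-OH, and the chelated 2-OH may compete, giving mixtures of mono- and dibenzyl ethers. The fallback sets out from 1 and comes back at 2; it over-protects and then deprotects under chelation control. Benzylation of the two most reactive phenols (BnBr 2.2 equiv, K2CO3, DMF) should give 2,4-bis(benzyloxy)-6-hydroxybenzaldehyde F4. Cleavage of the benzyl ether ortho to the formyl group with MgBr2·OEt2 (PhMe/Et2O, reflux) then returns 2.

**Further compounds**

F1 | step 8 | (3R)-7-(benzyloxy)-2-[3,4-bis(benzyloxy)phenyl]-5-[(triisopropylsilyl)oxy]chroman-3-ol, C2 epimers | CC(C)[Si](Oc1cc(OCc3ccccc3)cc2c1C[C@@H](O)C(c1ccc(OCc3ccccc3)c(OCc3ccccc3)c1)O2)(C(C)C)C(C)C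
F2 | step 8 | 7-(benzyloxy)-2-[3,4-bis(benzyloxy)phenyl]-5-[(triisopropylsilyl)oxy]chroman-3-one | CC(C)[Si](Oc1cc(OCc3ccccc3)cc2c1CC(=O)C(c1ccc(OCc3ccccc3)c(OCc3ccccc3)c1)O2)(C(C)C)C(C)C
F3 | step 8 | (2R,3R)-7-(benzyloxy)-2-[3,4-bis(benzyloxy)phenyl]-5-[(triisopropylsilyl)oxy]chroman-3-ol | CC(C)[Si](Oc1cc(OCc3ccccc3)cc2c1C[C@@H](O)[C@@H](c1ccc(OCc3ccccc3)c(OCc3ccccc3)c1)O2)(C(C)C)C(C)C
F0 | step 7 | none | none
F4 | step 1 | 2,4-bis(benzyloxy)-6-hydroxybenzaldehyde | O=Cc1c(O)cc(OCc2ccccc2)cc1OCc1ccccc1
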